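**Assumption:** the target has no stereocentres, so it is achiral and there is no enantiomer to set. The only stereocentres in the route (C6 and C1 of the cyclohexane intermediates 3, 4, 5 and 8) are racemic and are destroyed on aromatisation.

## Retrosynthetic overview
1. Target ⇒ tert-butyl ester 9 (final TFA cleavage). The ring B aryl ester is formed before ring B is aromatised: 9 ⇐ DDQ dehydrogenation of the cyclohexadienyl enol ester 8.
2. Enol ester 8 ⇐ O-acylation of the cyclic 1,3-dione 3 (which becomes ring B) with the ring A acid 7.
3. Ring A is built from the same dione 3. The Cl is placed regiospecifically at the dione C3, the carbon between the two C=O groups, which avoids arene-chlorination regiochemistry. The 4-OMe is installed as an enol ether, and DDQ aromatises the dienol ether 5 to 6, which TFA converts to acid 7.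
4. Dione 3 ⇐ Michael–Claisen annulation of tert-butyl acetoacetate (1) and methyl (E)-hex-2-enoate (2). Both aromatic rings come from one commercial-building-block pair.

## Route

**Step 1**
Reactants: 1 (tert-butyl acetoacetate), 2 (methyl (E)-hex-2-enoate)
Product: 3 (tert-butyl 2,4-dioxo-6-propylcyclohexane-1-carboxylate, racemic, largely enolised)
Conditions: t-BuOK (2.1 equiv), THF/t-BuOH, 0 °C → reflux; then aq. HCl to pH ~3
Reagents that add atoms: none (MeOH is lost)
Why: Michael addition of the acetoacetate enolate to the enoate, then Claisen (Dieckmann) closure of the acetyl enolate onto the methyl ester, places the propyl group next to C1 and builds the six-membered ring in one pot.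

**Step 2**
Reactants: 3
Product: 4 (tert-butyl 3-chloro-2,4-dioxo-6-propylcyclohexane-1-carboxylate)
Conditions: NCS (1.05 equiv), CH2Cl2, 0 °C → rt
Reagents that add atoms: N-chlorosuccinimide, O=C1CCC(=O)N1Cl
Why: electrophilic chlorination of the enolised 1,3-dione, whose C3 is the most acidic and nucleophilic carbon, puts Cl exactly between the future C2–OH and C4–OMe (the 3-Cl of the target).

**Step 3**
Reactants: 4
Product: 5 (tert-butyl 3-chloro-2-hydroxy-4-methoxy-6-propylcyclohexa-1,3-diene-1-carboxylate)
Conditions: TMSCHN2 (1.5 equiv), MeOH/toluene, 0 °C → rt; use the crude product directly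
Reagents that add atoms: trimethylsilyldiazomethane, C[Si](C)(C)[CH-][N+]#N (delivers CH3)
Why: O-methylation of the strongly acidic chloro-vinylogous acid is favoured at O4, because O2 is hindered by the adjacent CO2tBu and held in the chelated enol. This gives the dienol ether needed for mild aromatisation.

**Step 4**
Reactants: 5
Product: 6 (tert-butyl 3-chloro-2-hydroxy-4-methoxy-6-propylbenzoate)
Conditions: DDQ (1.1 equiv), dry 1,4-dioxane, rt → 50 °C
Reagents that add atoms: none (DDQ only removes H2)
Why: DDQ abstracts hydride from C5–H, which is allylic to the methoxy-substituted diene. The resulting cation is stabilised by OMe and loses H+ from C6, so the aromatic ring forms by dehydrogenative aromatisation.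

**Step 5**
Reactants: 6
Product: 7 (3-chlorodivaricatinic acid, 3-chloro-2-hydroxy-4-methoxy-6-propylbenzoic acid)
Conditions: TFA/CH2Cl2 (1:4), 0 °C → rt, 2 h; evaporate below 30 °C
Reagents that add atoms: none (isobutylene is lost)
Why: acidolysis of the tert-butyl ester by the SN1/E1 pathway; the aryl chloride, aryl methyl ether and phenol are untouched, and the low temperature avoids decarboxylation of the salicylic acid.

**Step 6**
Reactants: 7 (acid), 3 (dione)
Product: 8 (tert-butyl 4-[(3-chloro-2-hydroxy-4-methoxy-6-propylbenzoyl)oxy]-2-hydroxy-6-propylcyclohexa-1,3-diene-1-carboxylate)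
Conditions: EDC·HCl (1.3 equiv), DMAP (0.1 equiv), CH2Cl2, 0 °C → rt, 12 h
Reagents that add atoms: none (water is lost)
Why: Steglich-type O-acylation of the acidic dione enol. The ring A 2-OH is intramolecularly H-bonded and unreactive, and O2 of the dione is chelated to the ester, so acylation occurs at O4. This sets the 4-O-acyl (depside) connectivity before ring B exists.

**Step 7**
Reactants: 8
Product: 9 (tert-butyl 4-[(3-chloro-2-hydroxy-4-methoxy-6-propylbenzoyl)oxy]-2-hydroxy-6-propylbenzoate)
Conditions: DDQ (1.3 equiv), dry 1,4-dioxane, 60–80 °C
Reagents that add atoms: none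
Why: Proposed new method: late-stage dehydrogenative aromatisation that releases the aryl ester as the ring forms. Hydride abstraction at C5–H gives a cation stabilised by the enol-ester oxygen, and loss of H+ from C6 gives the aromatic ring. The closest known reactions are DDQ aromatisation of cyclohexadienes and of dienol ethers (step 4). The enol ester is a weaker donor than the enol ether, so heating is needed.

**Step 8**
Reactants: 9
Product: 10 (3-chlorodivaricatic acid)
Conditions: TFA/CH2Cl2 (1:4), 0 °C → rt, 3 h
Reagents that add atoms: none
Why: acidolysis of the tert-butyl ester, with no hydrogenolysis step that could dechlorinate the ring. The diaryl ester, OMe and Ar–Cl survive, and the product is the target.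

## Self-check summary
- **Structure match:** ring A is C1-COO, C2-OH, C3-Cl, C4-OMe, C5-H, C6-Pr, and ring B is 2-OH, 4-O-acyl, 6-Pr with COOH at C1. This matches the target SMILES. Formula C21H23ClO7 is reached by 3 (C14H22O4) + 7 (C11H13ClO4) − H2O − H2 − C4H8.
- **Functional-group survival:** tert-butyl esters survive the base, NCS, TMSCHN2, DDQ and EDC steps, and are cleaved only in steps 5 and 8. No Pd/H2 is used, so the Ar–Cl is safe. The aryl ester is formed at step 6 and is never exposed to strong base or nucleophiles.
- **Stereocentres:** the target has none, and all racemic sp3 centres are removed in steps 4 and 7.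

## Compound list
| # | Name | SMILES | Role |
|---|---|---|---|
| 1 | tert-Butyl acetoacetate | CC(=O)CC(=O)OC(C)(C)C | starting material |
| 2 | Methyl (E)-hex-2-enoate | CCC/C=C/C(=O)OC | starting material |
| 3 | tert-Butyl 2,4-dioxo-6-propylcyclohexane-1-carboxylate (racemic) | CCCC1CC(=O)CC(=O)C1C(=O)OC(C)(C)C | intermediate |
| 4 | tert-Butyl 3-chloro-2,4-dioxo-6-propylcyclohexane-1-carboxylate (racemic) | CCCC1CC(=O)C(Cl)C(=O)C1C(=O)OC(C)(C)C | intermediate |
| 5 | tert-Butyl 3-chloro-2-hydroxy-4-methoxy-6-propylcyclohexa-1,3-diene-1-carboxylate (racemic) | CCCC1CC(OC)=C(Cl)C(O)=C1C(=O)OC(C)(C)C | intermediate |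
| 6 | tert-Butyl 3-chloro-2-hydroxy-4-methoxy-6-propylbenzoate | CCCc1cc(OC)c(Cl)c(O)c1C(=O)OC(C)(C)C | intermediate |
| 7 | 3-Chloro-2-hydroxy-4-methoxy-6-propylbenzoic acid | CCCc1cc(OC)c(Cl)c(O)c1C(=O)O | intermediate |
| 8 | Enol ester of 7 with 3 (tert-butyl 4-acyloxy-2-hydroxy-6-propylcyclohexa-1,3-diene-1-carboxylate, racemic) | CCCC1CC(OC(=O)c2c(CCC)cc(OC)c(Cl)c2O)=CC(O)=C1C(=O)OC(C)(C)C | intermediate |
| 9 | tert-Butyl ester of the target depside | CCCc1cc(OC(=O)c2c(CCC)cc(OC)c(Cl)c2O)cc(O)c1C(=O)OC(C)(C)C | intermediate |
| 10 | 3-Chlorodivaricatic acid | CCCc1cc(OC(=O)c2c(CCC)cc(OC)c(Cl)c2O)cc(O)c1C(=O)O | target |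

**Total steps:** 8. **Longest linear sequence:** 8 (1 → 3 → 4 → 5 → 6 → 7 → 8 → 9 → 10). Dione 3 is reused as the ring B partner in step 6.

## Three steps most likely to fail
1. **Step 7 (DDQ aromatisation of the enol ester diene):** the diene is less electron-rich than the enol ether in step 4, so it may be sluggish or give over-oxidation. Fallback: change the order. Aromatise 3 first (I2, MeOH) to tert-butyl 2,4-dihydroxy-6-propylbenzoate, then couple it with 7 at the more acidic 4-OH using EDC/DMAP, and finish with TFA.
2. **Step 6 (regioselective O4-acylation):** C3-acylation (triketone formation), O2-acylation, or self-condensation of the salicylic acid are possible. Fallback: protect 7 as its 2-O-TBS acid chloride, acylate the dione 3 at −78 °C with Et3N, then run DDQ and TFA, and finish with HF·pyridine.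
3. **Step 3 (O4-methylation selectivity):** O2- or C-methylation would give the wrong isomer. Fallback: aromatise chlorodione 4 directly (I2, MeOH, reflux) to the tert-butyl 3-chlorodivarate, then do regioselective 4-O-methylation (MeI, KHCO3, DMF), which exploits the chelated 2-OH.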